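**Plan**
1. Retrosynthetic cuts, in order: the three O–Si bonds (last step); the C2–C3 bond of ring C, leading back to an aryl benzyl ether whose O1–CH2 carbon (future C2) faces a diazoketone carbon (future C3); the C=N2 bond (back to an acetyl group); the O1–CH2 ether bond between the ring A and ring B fragments; the aryl–prenyl bond of ring B.
2. Feature used: C2 is benzylic to the electron-rich ring B and bound to the ring oxygen O1, so as a CH2 group its C–H bonds are hydridic. It lies 1,6 to C3, the carbon alpha to the C4 ketone, which can be turned into a carbene.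
3. Forward: ring B alcohol from 5-bromovanillin (silylation, prenyl coupling, reduction); ring A ketone from 2,4,6-trihydroxyacetophenone (bis-silylation); both joined through the O1–C2 ether bond; diazo transfer to the acetyl group; ring C closes by C–H insertion; fluoride frees the three phenols.
4. Stereochemistry: C2, the only stereocentre, is created in the ring closure by a chiral dirhodium carboxylate that selects one of the two enantiotopic benzylic hydrogens. All later conditions are non-basic so the flavanone does not ring-open and racemise.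

Key step: step 7

Assumption: Rh2(PTTL)4 is taken as whichever enantiomer delivers the (2S) product. The sense of induction cannot be predicted safely for this substrate, so it is checked on a small scale against racemate made with Rh2(OAc)4. Commercial 2,4,6-trihydroxyacetophenone monohydrate is dried before use.

**Step 1**
Reactants: 1 5-bromovanillin (3-bromo-4-hydroxy-5-methoxybenzaldehyde)
Product: 2 3-bromo-5-methoxy-4-(triisopropylsilyloxy)benzaldehyde
Conditions: TIPSCl (1.2 equiv), imidazole (2.5 equiv), DMF, rt to 40 °C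
Reagents that add atoms: chlorotriisopropylsilane, CC(C)[Si](Cl)(C(C)C)C(C)C
Why: Silylation of the acidic phenol through the N-silylimidazolium species should give an aryl silyl ether that keeps the phenol from protonating the allylstannane in step 2 and survives all later steps until fluoride removes it.

**Step 2**
Reactants: 2 3-bromo-5-methoxy-4-(triisopropylsilyloxy)benzaldehyde; 3 tributyl(3-methylbut-2-en-1-yl)stannane
Product: 4 3-methoxy-5-(3-methylbut-2-en-1-yl)-4-(triisopropylsilyloxy)benzaldehyde
Conditions: Pd(PPh3)4 (5 mol %), DMF, degassed, 90 °C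
Reagents that add atoms: none
Why: Stille coupling: oxidative addition of zerovalent palladium into the C–Br bond (activated by the para formyl group), transmetalation, and reductive elimination at the less hindered allyl terminus should give the linear prenyl arene.

**Step 3**
Reactants: 4 3-methoxy-5-(3-methylbut-2-en-1-yl)-4-(triisopropylsilyloxy)benzaldehyde
Product: 5 [3-methoxy-5-(3-methylbut-2-en-1-yl)-4-(triisopropylsilyloxy)phenyl]methanol
Conditions: NaBH4, MeOH/THF (1:1), 0 °C
Reagents that add atoms: none
Why: Borohydride 1,2-reduction of the aldehyde should leave the trisubstituted alkene and the aryl silyl ether untouched.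

**Step 4**
Reactants: 6 2,4,6-trihydroxyacetophenone
Product: 7 1-[2-hydroxy-4,6-bis(triisopropylsilyloxy)phenyl]ethan-1-one
Conditions: TIPSCl (2.1 equiv), imidazole (4.5 equiv), DMF, 0 °C to rt
Reagents that add atoms: chlorotriisopropylsilane, CC(C)[Si](Cl)(C(C)C)C(C)C
Why: Selective silylation: the para hydroxyl and then one ortho hydroxyl react, while the last hydroxyl, strongly hydrogen-bonded to the ketone and flanked by it, should stay free, as is usual for bis-protection of phloroacetophenone.

**Step 5**
Reactants: 7 1-[2-hydroxy-4,6-bis(triisopropylsilyloxy)phenyl]ethan-1-one; 5 [3-methoxy-5-(3-methylbut-2-en-1-yl)-4-(triisopropylsilyloxy)phenyl]methanol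
Product: 8 1-{2-[(3-methoxy-5-(3-methylbut-2-en-1-yl)-4-(triisopropylsilyloxy)phenyl)methoxy]-4,6-bis(triisopropylsilyloxy)phenyl}ethan-1-one
Conditions: PPh3 (1.3 equiv), DIAD (1.3 equiv), THF, 0 °C to rt
Reagents that add atoms: none
Why: Mitsunobu etherification: the chelated phenol is acidic enough to protonate the betaine and its phenoxide displaces the primary benzylic alkoxyphosphonium ion, under neutral conditions that spare the aryl silyl ethers.

**Step 6**
Reactants: 8 1-{2-[(3-methoxy-5-(3-methylbut-2-en-1-yl)-4-(triisopropylsilyloxy)phenyl)methoxy]-4,6-bis(triisopropylsilyloxy)phenyl}ethan-1-one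
Product: 10 2-diazo-1-{2-[(3-methoxy-5-(3-methylbut-2-en-1-yl)-4-(triisopropylsilyloxy)phenyl)methoxy]-4,6-bis(triisopropylsilyloxy)phenyl}ethan-1-one, via trifluoroacetylated 1,3-diketone 9 (not isolated)
Conditions: LiN(SiMe3)2 (1.1 equiv), THF, −78 °C; CF3CO2CH2CF3 (1.2 equiv), −78 °C; then MsN3 (1.5 equiv), Et3N (1.5 equiv), H2O (1 equiv), MeCN, rt
Reagents that add atoms: methanesulfonyl azide, CS(=O)(=O)N=[N+]=[N-]; 2,2,2-trifluoroethyl trifluoroacetate, O=C(OCC(F)(F)F)C(F)(F)F (its trifluoroacetyl group stays only in 9)
Why: Detrifluoroacetylative (Regitz-type) diazo transfer: the acetyl methyl group is the only enolisable site, its lithium enolate is C-trifluoroacetylated, and diazo transfer to the activated methylene followed by loss of the trifluoroacetyl group should give the diazomethyl ketone.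

**Step 7**
Reactants: 10 2-diazo-1-{2-[(3-methoxy-5-(3-methylbut-2-en-1-yl)-4-(triisopropylsilyloxy)phenyl)methoxy]-4,6-bis(triisopropylsilyloxy)phenyl}ethan-1-one
Product: 11 (2S)-2-[3-methoxy-5-(3-methylbut-2-en-1-yl)-4-(triisopropylsilyloxy)phenyl]-5,7-bis(triisopropylsilyloxy)-2,3-dihydro-4H-chromen-4-one
Conditions: Rh2(PTTL)4, dirhodium tetrakis[N-phthaloyl-tert-leucinate] (1 mol %) of the required handedness, CH2Cl2, 0 °C, slow addition of 10 to a final 0.01 M
Reagents that add atoms: none
Why: The divalent rhodium catalyst decomposes diazoketone 10 with loss of N2 to an electrophilic rhodium-bound carbene at the future C3, and the ArO–CH2 carbon (future C2) lies 1,6 to it with C–H bonds made hydridic by the lone pair of O1 and by the 4-silyloxy-3-methoxyphenyl ring, so hydride-like transfer to the carbene carbon and C2–C3 bond formation should occur through one three-centre transition state (C–H insertion). The closest known reaction type is the dirhodium-carboxylate-catalysed intramolecular C–H insertion of 2-alkoxyaryl diazoketones next to the ether oxygen, which gives chroman-4-ones. Ring C closes in a six-membered transition state made of C3, C4, C4a, C8a, O1 and C2 (1,6 insertion; in the stepwise limit, hydride shift followed by 6-(enolendo)-endo-trig collapse of a rhodium enolate onto the O-aryl oxocarbenium ion). C2 is the only new stereocentre and is set under catalyst control, the chiral carboxylate wall selecting one of the two enantiotopic benzylic hydrogens, with the sense checked as stated above. The step needs chemoselectivity for insertion over attack of O1 on the carbene (oxonium ylide, then 1,2-benzyl shift to a 2-benzylbenzofuran-3-one), over reaction at the other ortho oxygen and over cyclopropanation of the prenyl alkene. O1 is a weak donor because its lone pair is conjugated with the ortho acyl group, the other ortho oxygen is shielded by a bulky silyl group whose silicon carries no hydrogen, the two benzylic hydrogens are the only ones 1,6 to the carbene, and the prenyl alkene could be reached only through an eleven-membered ring or bimolecularly, which slow addition at high dilution disfavours.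

**Step 8**
Reactants: 11 (2S)-2-[3-methoxy-5-(3-methylbut-2-en-1-yl)-4-(triisopropylsilyloxy)phenyl]-5,7-bis(triisopropylsilyloxy)-2,3-dihydro-4H-chromen-4-one
Product: 12 (2S)-5,7-dihydroxy-2-[4-hydroxy-3-methoxy-5-(3-methylbut-2-en-1-yl)phenyl]-2,3-dihydro-4H-chromen-4-one
Conditions: TBAF (3.5 equiv), AcOH (3.5 equiv), THF, 0 °C to rt; work-up at pH 5–6
Reagents that add atoms: none
Why: Fluoride-induced cleavage of the three aryl silyl ethers, buffered with acetic acid so that no free phenoxide opens ring C (retro-oxa-Michael or quinone methide pathway) and racemises C2, and without acid strong enough to cyclise the prenyl group onto the neighbouring phenol.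

**Compound list**
1 | 5-bromovanillin (3-bromo-4-hydroxy-5-methoxybenzaldehyde) | COc1cc(C=O)cc(Br)c1O | starting material
2 | 3-bromo-5-methoxy-4-(triisopropylsilyloxy)benzaldehyde | COc1cc(C=O)cc(Br)c1O[Si](C(C)C)(C(C)C)C(C)C | intermediate
3 | tributyl(3-methylbut-2-en-1-yl)stannane | CCCC[Sn](CCCC)(CCCC)CC=C(C)C | starting material
4 | 3-methoxy-5-(3-methylbut-2-en-1-yl)-4-(triisopropylsilyloxy)benzaldehyde | COc1cc(C=O)cc(CC=C(C)C)c1O[Si](C(C)C)(C(C)C)C(C)C | intermediate
5 | [3-methoxy-5-(3-methylbut-2-en-1-yl)-4-(triisopropylsilyloxy)phenyl]methanol | COc1cc(CO)cc(CC=C(C)C)c1O[Si](C(C)C)(C(C)C)C(C)C | intermediate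
6 | 2,4,6-trihydroxyacetophenone | CC(=O)c1c(O)cc(O)cc1O | starting material
7 | 1-[2-hydroxy-4,6-bis(triisopropylsilyloxy)phenyl]ethan-1-one | CC(=O)c1c(O)cc(O[Si](C(C)C)(C(C)C)C(C)C)cc1O[Si](C(C)C)(C(C)C)C(C)C | intermediate
8 | 1-{2-[(3-methoxy-5-(3-methylbut-2-en-1-yl)-4-(triisopropylsilyloxy)phenyl)methoxy]-4,6-bis(triisopropylsilyloxy)phenyl}ethan-1-one | CC(=O)c1c(OCc2cc(OC)c(O[Si](C(C)C)(C(C)C)C(C)C)c(CC=C(C)C)c2)cc(O[Si](C(C)C)(C(C)C)C(C)C)cc1O[Si](C(C)C)(C(C)C)C(C)C | intermediate
9 | 4,4,4-trifluoro-1-{2-[(3-methoxy-5-(3-methylbut-2-en-1-yl)-4-(triisopropylsilyloxy)phenyl)methoxy]-4,6-bis(triisopropylsilyloxy)phenyl}butane-1,3-dione (formed as its lithium enolate) | O=C(CC(=O)C(F)(F)F)c1c(OCc2cc(OC)c(O[Si](C(C)C)(C(C)C)C(C)C)c(CC=C(C)C)c2)cc(O[Si](C(C)C)(C(C)C)C(C)C)cc1O[Si](C(C)C)(C(C)C)C(C)C | intermediate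
10 | 2-diazo-1-{2-[(3-methoxy-5-(3-methylbut-2-en-1-yl)-4-(triisopropylsilyloxy)phenyl)methoxy]-4,6-bis(triisopropylsilyloxy)phenyl}ethan-1-one | [N-]=[N+]=CC(=O)c1c(OCc2cc(OC)c(O[Si](C(C)C)(C(C)C)C(C)C)c(CC=C(C)C)c2)cc(O[Si](C(C)C)(C(C)C)C(C)C)cc1O[Si](C(C)C)(C(C)C)C(C)C | intermediate
11 | (2S)-2-[3-methoxy-5-(3-methylbut-2-en-1-yl)-4-(triisopropylsilyloxy)phenyl]-5,7-bis(triisopropylsilyloxy)-2,3-dihydro-4H-chromen-4-one | COc1cc([C@@H]2CC(=O)c3c(O[Si](C(C)C)(C(C)C)C(C)C)cc(O[Si](C(C)C)(C(C)C)C(C)C)cc3O2)cc(CC=C(C)C)c1O[Si](C(C)C)(C(C)C)C(C)C | intermediate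
12 | (2S)-5,7-dihydroxy-2-[4-hydroxy-3-methoxy-5-(3-methylbut-2-en-1-yl)phenyl]-2,3-dihydro-4H-chromen-4-one | COc1cc([C@@H]2CC(=O)c3c(O)cc(O)cc3O2)cc(CC=C(C)C)c1O | target

**Total step count:** 8
**Longest linear sequence:** 7 steps (steps 1, 2, 3, 5, 6, 7, 8); step 4 is the one-step ring A branch.

**Steps most likely to fail**

Step 7. The ether oxygen O1 may capture the carbene (oxonium ylide, then 1,2-shift of the benzyl group) faster than the C–H bond inserts, or the catalyst may discriminate poorly between the two enantiotopic hydrogens. The fallback sets out from 7 and 4 and comes back at 11. Ketone 7 and aldehyde 4 are condensed with pyrrolidine (0.5 equiv) in EtOH at 50 °C to the 2'-hydroxychalcone F1, which under the same conditions should close by oxa-Michael addition of the free phenol to the racemic flavanone F2. Kinetic resolution of F2 by asymmetric transfer hydrogenation (RuCl(p-cymene)[(R,R)-TsDPEN], HCO2H/Et3N, EtOAc, rt, stopped near half conversion) is expected to reduce the (2R) enantiomer to the cis-flavan-4-ol F3. The (2S) flavanone, which is 11, stays behind and is separated by chromatography.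

Step 6. In the lithium enolate the ortho silyl group may migrate from the aryl oxygen to the enolate oxygen, or silyl groups may be lost in the aqueous amine stage. The fallback sets out from 8 and comes back at 10 without any strong base. Ketone 8 is condensed with N,N-dimethylformamide dimethyl acetal (toluene, 100 °C) to the enaminone F4. Diazo transfer from tosyl azide to F4 (MeCN, rt to 40 °C; cycloaddition to the enamine double bond, then fragmentation of the triazoline) should give 10.

Step 2. The allyl unit may transpose at palladium, so that coupling takes place at the dimethyl-substituted terminus, and oxidative addition beside the bulky silyl ether may be slow. The fallback sets out from 2 and comes back at 4, building the prenyl group in two operations. Stille coupling of 2 with allyltributylstannane (Pd(PPh3)4, toluene, 100 °C), which has no regiochemical ambiguity, should give the allyl arene F5. Cross metathesis of F5 with excess 2-methylbut-2-ene (second-generation Grubbs catalyst, CH2Cl2, 40 °C) should then give 4.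

**Further compounds**
F1 | step 7 | (E)-1-[2-hydroxy-4,6-bis(triisopropylsilyloxy)phenyl]-3-[3-methoxy-5-(3-methylbut-2-en-1-yl)-4-(triisopropylsilyloxy)phenyl]prop-2-en-1-one | O=C(/C=C/c1cc(OC)c(O[Si](C(C)C)(C(C)C)C(C)C)c(CC=C(C)C)c1)c1c(O)cc(O[Si](C(C)C)(C(C)C)C(C)C)cc1O[Si](C(C)C)(C(C)C)C(C)C
F2 | step 7 | racemic 2-[3-methoxy-5-(3-methylbut-2-en-1-yl)-4-(triisopropylsilyloxy)phenyl]-5,7-bis(triisopropylsilyloxy)-2,3-dihydro-4H-chromen-4-one | COc1cc(C2CC(=O)c3c(O[Si](C(C)C)(C(C)C)C(C)C)cc(O[Si](C(C)C)(C(C)C)C(C)C)cc3O2)cc(CC=C(C)C)c1O[Si](C(C)C)(C(C)C)C(C)C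
F3 | step 7 | (2R,4R)-2-[3-methoxy-5-(3-methylbut-2-en-1-yl)-4-(triisopropylsilyloxy)phenyl]-5,7-bis(triisopropylsilyloxy)-3,4-dihydro-2H-chromen-4-ol | COc1cc([C@H]2C[C@@H](O)c3c(O[Si](C(C)C)(C(C)C)C(C)C)cc(O[Si](C(C)C)(C(C)C)C(C)C)cc3O2)cc(CC=C(C)C)c1O[Si](C(C)C)(C(C)C)C(C)C
F4 | step 6 | (E)-3-(dimethylamino)-1-{2-[(3-methoxy-5-(3-methylbut-2-en-1-yl)-4-(triisopropylsilyloxy)phenyl)methoxy]-4,6-bis(triisopropylsilyloxy)phenyl}prop-2-en-1-one | CN(C)/C=C/C(=O)c1c(OCc2cc(OC)c(O[Si](C(C)C)(C(C)C)C(C)C)c(CC=C(C)C)c2)cc(O[Si](C(C)C)(C(C)C)C(C)C)cc1O[Si](C(C)C)(C(C)C)C(C)C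
F5 | step 2 | 3-methoxy-5-(prop-2-en-1-yl)-4-(triisopropylsilyloxy)benzaldehyde | C=CCc1cc(C=O)cc(OC)c1O[Si](C(C)C)(C(C)C)C(C)C
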